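**Retrosynthetic overview**
1. Daphnodorin C ⇐ penta-O-benzyl ether 14 by global hydrogenolysis.
2. 14 ⇐ aldehyde 13: an NHC-catalysed enantioselective dearomatising hydroacylation of the benzofuran C2=C3 bond closes the coumaranone and sets the spiro carbon and the adjacent C–H centre in one step.
3. 13 ⇐ 3-iodobenzofuran 11 + salicylaldehyde 12 (Cu C–O coupling); 11 ⇐ (S)-flavan 7 by C8 iodination, Sonogashira coupling and iodocyclisation through the free 7-OH.
4. 7 ⇐ flavylium salt 5 (C4 hydride reduction, then Ir asymmetric hydrogenation); 5 ⇐ aldehyde 3 + 4'-(benzyloxy)acetophenone 4.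
5. Ring order: pyrylium → chroman → benzofuran → (dearomatisation) coumaranone and dihydrofuran together.

Assumption: the configuration is taken exactly as written in the SMILES (all three centres S; the dihydrofuran 4-hydroxyphenyl is cis to the coumaranone ring O and trans to C=O). For each chiral catalyst the antipode giving this sense is used.

**Route**

Step 1
Reactants: 1, 2,4,6-trihydroxybenzaldehyde
Product: 2, 2-hydroxy-4,6-bis(methoxymethoxy)benzaldehyde
Conditions: MOMCl (2.2 equiv), i-Pr2NEt, CH2Cl2, 0 °C → rt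
Reagents that add atoms: chloromethyl methyl ether, COCCl
Why: Phenol O-alkylation; the 4-OH and one ortho-OH react, and the remaining OH is deactivated by its hydrogen bond to the aldehyde.

Step 2
Reactants: 2, 2-hydroxy-4,6-bis(methoxymethoxy)benzaldehyde
Product: 3, 2-(benzyloxy)-4,6-bis(methoxymethoxy)benzaldehyde
Conditions: BnBr, K2CO3, DMF, 60 °C
Reagents that add atoms: benzyl bromide, BrCc1ccccc1
Why: Williamson etherification of the chelated phenol under forcing conditions; this places the only permanent group on the oxygen that becomes flavan O5.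

Step 3
Reactants: 3, 2-(benzyloxy)-4,6-bis(methoxymethoxy)benzaldehyde; 4, 4'-(benzyloxy)acetophenone
Product: 5, 5-(benzyloxy)-2-[4-(benzyloxy)phenyl]-7-hydroxychromenylium tetrafluoroborate
Conditions: HCl, MeOH, 40 °C, evaporate; then 4, HBF4·OEt2, AcOH/EtOAc, rt, precipitate with Et2O
Reagents that add atoms: tetrafluoroboric acid (BF4⁻ counter-ion), [H+].F[B-](F)(F)F
Why: Robinson flavylium synthesis (acid aldol condensation, then cyclodehydration) after acid removal of both MOM groups; only the OH ortho to CHO can close the pyrylium, so benzyl ends on O5 and the free OH on O7.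

Step 4
Reactants: 5, the 7-hydroxyflavylium salt
Product: 6, 5-(benzyloxy)-2-[4-(benzyloxy)phenyl]-4H-chromen-7-ol
Conditions: Hantzsch ester (1.1 equiv), 2,6-lutidine, CH2Cl2, 0 °C, under N2
Reagents that add atoms: none
Why: Hydride transfer to C4, the soft electrophilic site of flavylium ions, gives the achiral 2-aryl-4H-chromene; the buffer prevents re-protonation and over-reduction.

Step 5
Reactants: 6, the 4H-chromene
Product: 7, (2S)-5-(benzyloxy)-2-[4-(benzyloxy)phenyl]chroman-7-ol
Conditions: [Ir(cod)(chiral P,N ligand, PHOX type)]BArF (1 mol %), H2 (50 bar), CH2Cl2, rt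
Reagents that add atoms: none
Why: Ir-catalysed asymmetric hydrogenation of the cyclic enol ether sets flavan C2 as S by catalyst control; aryl benzyl ethers are inert to homogeneous Ir/H2.

Step 6
Reactants: 7, the (2S)-flavan-7-ol
Product: 8, (2S)-5-(benzyloxy)-2-[4-(benzyloxy)phenyl]-8-iodochroman-7-ol
Conditions: NIS (1.0 equiv), CH2Cl2/DMF, −40 → 0 °C
Reagents that add atoms: N-iodosuccinimide, O=C1CCC(=O)N1I
Why: Electrophilic aromatic iodination ortho to the free phenol; C8 is preferred over C6 because the 5-O-benzyl group is forced by the peri C4 methylene to lie over C6.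

Step 7
Reactants: 8, the 8-iodoflavan-7-ol; 9, 1-(benzyloxy)-4-ethynylbenzene
Product: 10, (2S)-5-(benzyloxy)-2-[4-(benzyloxy)phenyl]-8-{[4-(benzyloxy)phenyl]ethynyl}chroman-7-ol
Conditions: Pd(PPh3)2Cl2 (3 mol %), CuI (3 mol %), Et3N, THF, rt, degassed
Reagents that add atoms: none beyond 9
Why: Sonogashira coupling of the aryl iodide; at room temperature the o-alkynylphenol is isolated before it cyclises.

Step 8
Reactants: 10, the o-alkynylphenol
Product: 11, (2S)-5-(benzyloxy)-2,8-bis[4-(benzyloxy)phenyl]-9-iodo-3,4-dihydro-2H-furo[2,3-h]chromene (furan O on flavan C7, iodine on the furan carbon attached to flavan C8)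
Conditions: I2 (2 equiv), NaHCO3, MeCN, rt
Reagents that add atoms: iodine, II
Why: 5-endo-dig iodocyclisation; the free phenol is the only competent nucleophile, so the furan forms on O7 and the chroman oxygen is not involved.

Step 9
Reactants: 1, 2,4,6-trihydroxybenzaldehyde
Product: 12, 2,4-bis(benzyloxy)-6-hydroxybenzaldehyde
Conditions: BnBr (2.1 equiv), K2CO3, DMF, rt
Reagents that add atoms: benzyl bromide, BrCc1ccccc1
Why: Selective double Williamson etherification; the last ortho-OH stays free because it is hydrogen-bonded to the aldehyde.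

Step 10
Reactants: 11, the 3-iodobenzofuran; 12, 2,4-bis(benzyloxy)-6-hydroxybenzaldehyde
Product: 13, 2,4-bis(benzyloxy)-6-({(2S)-5-(benzyloxy)-2,8-bis[4-(benzyloxy)phenyl]-3,4-dihydro-2H-furo[2,3-h]chromen-9-yl}oxy)benzaldehyde
Conditions: CuI (10 mol %), picolinic acid (20 mol %), K3PO4, DMSO, 90 °C
Reagents that add atoms: none beyond 12
Why: Ullmann-type Cu-catalysed diaryl ether formation; 12 has one free OH and 11 has none, so only one ether can form.

Step 11
Reactants: 13, the 3-(2-formylaryloxy)-2-arylbenzofuran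
Product: 14, penta-O-benzyl-daphnodorin C (spiro C S, dihydrofuran CH S, flavan C2 S)
Conditions: aminoindanol-derived chiral N-aryl triazolium salt (15 mol %), DBU (30 mol %), 1,4-dioxane, 100 °C, under Ar
Reagents that add atoms: none
Why: Proposed new method: the Breslow intermediate of the aldehyde bonds to the benzofuran C3 (5-exo) while its enol O–H proton is delivered to C2 on the same face (concerted, Conia-ene-like), so acyl and H add syn, which places H cis to C=O and the aryl cis to the coumaranone O as in the target, and the chiral carbene chooses the π-face so both new centres are set by the catalyst independently of the remote flavan centre; C3 is the favoured site because benzofurans take a proton at C2 and the developing C3 cation is stabilised by the aryloxy oxygen and the tri-oxygenated benzo ring; the closest known reactions are the NHC-catalysed dearomatising hydroacylation of benzofurans to spiro-chromanones (6-exo) and the enantioselective intramolecular Stetter route to 2,2-disubstituted benzofuran-3(2H)-ones (same 5-exo closure).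

Step 12
Reactants: 14, penta-O-benzyl-daphnodorin C
Product: 15, daphnodorin C
Conditions: H2 (1 atm), 20% Pd(OH)2/C, EtOAc/MeOH, rt, stopped after uptake of 5 equiv
Reagents that add atoms: none
Why: Neutral hydrogenolysis of the five aryl benzyl ethers, which cleave faster than the two ring benzylic C–O bonds; no acid or base is used, so the spiro centre and the C–H centre are not disturbed.

**Compound list**
1 | 2,4,6-trihydroxybenzaldehyde | O=Cc1c(O)cc(O)cc1O | starting material
2 | 2-hydroxy-4,6-bis(methoxymethoxy)benzaldehyde | O=Cc1c(O)cc(OCOC)cc1OCOC | intermediate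
3 | 2-(benzyloxy)-4,6-bis(methoxymethoxy)benzaldehyde | O=Cc1c(OCc2ccccc2)cc(OCOC)cc1OCOC | intermediate
4 | 4'-(benzyloxy)acetophenone | CC(=O)c1ccc(OCc2ccccc2)cc1 | starting material
5 | 5-(benzyloxy)-2-[4-(benzyloxy)phenyl]-7-hydroxychromenylium tetrafluoroborate | Oc1cc(OCc2ccccc2)c2ccc(-c3ccc(OCc4ccccc4)cc3)[o+]c2c1.F[B-](F)(F)F | intermediate
6 | 5-(benzyloxy)-2-[4-(benzyloxy)phenyl]-4H-chromen-7-ol | Oc1cc(OCc2ccccc2)c2CC=C(c3ccc(OCc4ccccc4)cc3)Oc2c1 | intermediate
7 | (2S)-5-(benzyloxy)-2-[4-(benzyloxy)phenyl]chroman-7-ol | Oc1cc(OCc2ccccc2)c2CC[C@@H](c3ccc(OCc4ccccc4)cc3)Oc2c1 | intermediate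
8 | (2S)-5-(benzyloxy)-2-[4-(benzyloxy)phenyl]-8-iodochroman-7-ol | Oc1cc(OCc2ccccc2)c2CC[C@@H](c3ccc(OCc4ccccc4)cc3)Oc2c1I | intermediate
9 | 1-(benzyloxy)-4-ethynylbenzene | C#Cc1ccc(OCc2ccccc2)cc1 | starting material
10 | (2S)-5-(benzyloxy)-2-[4-(benzyloxy)phenyl]-8-{[4-(benzyloxy)phenyl]ethynyl}chroman-7-ol | Oc1cc(OCc2ccccc2)c2CC[C@@H](c3ccc(OCc4ccccc4)cc3)Oc2c1C#Cc1ccc(OCc2ccccc2)cc1 | intermediate
11 | (2S)-5-(benzyloxy)-2,8-bis[4-(benzyloxy)phenyl]-9-iodo-3,4-dihydro-2H-furo[2,3-h]chromene | Ic1c(-c2ccc(OCc3ccccc3)cc2)oc2cc(OCc3ccccc3)c3CC[C@@H](c4ccc(OCc5ccccc5)cc4)Oc3c12 | intermediate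
12 | 2,4-bis(benzyloxy)-6-hydroxybenzaldehyde | O=Cc1c(O)cc(OCc2ccccc2)cc1OCc1ccccc1 | intermediate
13 | 2,4-bis(benzyloxy)-6-({(2S)-5-(benzyloxy)-2,8-bis[4-(benzyloxy)phenyl]-3,4-dihydro-2H-furo[2,3-h]chromen-9-yl}oxy)benzaldehyde | O=Cc1c(OCc2ccccc2)cc(OCc2ccccc2)cc1Oc1c(-c2ccc(OCc3ccccc3)cc2)oc2cc(OCc3ccccc3)c3CC[C@@H](c4ccc(OCc5ccccc5)cc4)Oc3c12 | intermediate
14 | penta-O-benzyl-daphnodorin C | O=C1c2c(OCc3ccccc3)cc(OCc3ccccc3)cc2O[C@]12c1c(cc(OCc3ccccc3)c3c1O[C@H](c1ccc(OCc4ccccc4)cc1)CC3)O[C@H]2c1ccc(OCc2ccccc2)cc1 | intermediate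
15 | daphnodorin C | O=C1c2c(O)cc(O)cc2O[C@]12c1c(cc(O)c3c1O[C@H](c1ccc(O)cc1)CC3)O[C@H]2c1ccc(O)cc1 | target

**Totals**
Total steps: 12. Longest linear sequence: 11 (steps 1–8, 10, 11, 12; step 9 is a one-step branch).

**Three steps most likely to fail**
1. Step 11 (hindered 2,6-dioxygenated aldehyde, tetrasubstituted benzofuran, possible 6-endo attack at C2). Fallback: oxidise the aldehyde of 13 to the acid, make the acid chloride, and run a dearomative ipso Friedel–Crafts acylation at the furan C3 with Et3SiH capture of the resulting 2-aryl oxocarbenium ion; this is racemic at the new centres, so the diastereomers relative to flavan C2 would be separated.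
2. Step 10 (electron-rich, hindered heteroaryl iodide with a chelated, electron-poor phenol). Fallback: reverse the polarity by converting 11 to the benzofuran-3-ol (Li–I exchange, B(OMe)3, H2O2) and forming the ether by SNAr on 2-fluoro-4,6-bis(benzyloxy)benzaldehyde.
3. Step 6 (C8 versus C6 iodination, or di-iodination). Fallback: iodinate before the pyran ring exists, at C5 of 2-(benzyloxy)-4,6-dihydroxybenzaldehyde (the carbon between the two free OH groups, which becomes flavan C8), and carry the aryl iodide through steps 3–5.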